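**Retrosynthetic overview** (labdane numbering: decalin C1–C10, side chain C11–C15, methylidene carbon C17)
1. Endgame: free the C15 acid from its methyl ester; C8=C17 by Wittig methylenation of an 8-ketone; the 8-ketone by hydroboration–oxidation of a Δ8(9) alkene; the axial 3-acetate from a 3-ketone.
2. C9–C11: Negishi coupling of a C9 enol triflate with the C11–C15 zinc reagent made from (R)-3-methylglutaric acid monomethyl ester, which carries C13.
3. Ring A: one-pot union of (S)-carvone (ring B), methyl isobutyrate (C3, C4 and both C4 methyls) and phenyl vinyl sulfone (C1, C2), forming C4–C5, C10–C1 and C2–C3.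
4. Enabling feature: ring A is a 3-oxygenated 4,4-dimethylcyclohexane fused at C5–C10; C5–C10 is the α,β-bond of a 2-methylcyclohexenone (C9 carbonyl), C3(O)–C4(Me)2 is an isobutyrate, and C1–C2 is a two-carbon Michael acceptor.
5. Ring order: ring B from the chiral pool, ring A in the key step; the C7 isopropenyl group of carvone steers C5 and C10 and is then excised.

Key step: step 1

Remark: the target is read as (3S,5S,9R,10S,13R) in labdane numbering, a trans-decalin with an axial 3-acetoxy group cis to H-5 and trans to the C10 methyl; (R)-3-methylglutaric acid monomethyl ester is taken as a commercial compound.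

**Step 1**
Reactants: 1 (S)-(+)-carvone; 2 methyl isobutyrate; 3 phenyl vinyl sulfone
Product: 7 trans-fused β-keto sulfone 7-isopropenyl-4,4,10-trimethyl-2-(phenylsulfonyl)decalin-3,9-dione, via lithium ester enolate 4 (not isolated), via lithium ketone enolate 5 (not isolated), via α-lithio sulfone 6 (not isolated)
Conditions: LiN(iPr)2, THF, −78 °C, 2; then 1, DMPU, −78 to −30 °C; then 3, −78 to 40 °C; aq. NH4Cl
Reagents that add atoms: none
Why: Conjugate addition of the lithium enolate of 2 to the enone of 1 forms C4–C5, the regiospecific C9–C10 enolate 5 adds to the vinyl sulfone to form C10–C1, and the α-sulfonyl carbanion 6 acylates itself on the ester to form C2–C3, the released methoxide deprotonating the β-keto sulfone so that the sequence ends in a stabilized enolate. The closest known reaction type is the three-component Michael–Michael–ring-closure annulation of an ester enolate, a cycloalkenone and a vinyl acceptor with Claisen termination. Ring A is closed by a 6-exo-trig intramolecular Claisen acylation of C2 on the C3 ester carbonyl. C5 is set by axial attack of the enolate anti to the C7 isopropenyl group, and C10 by attack of enolate 5 on the acceptor anti to the new bulky C5 substituent, which places C1 and C4 trans on ring B and so gives the trans-decalin with the angular methyl of the target series; C2 is not controlled and loses its substituent later. The step needs 1,4- over 1,2-addition and no enolate equilibration before the second Michael addition: the hindered α,α-disubstituted enolate and the α-methyl enone make the 1,2-adduct reversible, and 5 is kept at or below −30 °C until 3 is added.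

**Step 2**
Reactants: 7 trans-fused β-keto sulfone
Product: 9 keto sulfone 4,4,10-trimethyl-2-(phenylsulfonyl)-trans-decalin-3,9-dione, via methoxy hydroperoxide 8 (not isolated)
Conditions: O3, MeOH/CH2Cl2, −78 °C; then PhSH, FeSO4·7H2O, −78 °C to rt
Reagents that add atoms: none
Why: Hydrodealkenylation: Criegee ozonolysis of the 1,1-disubstituted alkene in methanol should give α-methoxy hydroperoxide 8, ferrous ion cleaves its O–O bond, β-scission of the alkoxy radical expels methyl acetate and the secondary C7 radical takes a hydrogen atom from the thiol, so that C7 becomes a methylene group while the non-enolized β-keto sulfone offers no other ozone-sensitive site.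

**Step 3**
Reactants: 9 keto sulfone
Product: 11 C9 enol triflate 4,4,10-trimethyl-3-oxo-2-(phenylsulfonyl)-trans-octal-8-en-9-yl trifluoromethanesulfonate, via dipotassium dianion 10 (not isolated)
Conditions: KN(SiMe3)2 (2.2 equiv), THF, −78 °C; then PhNTf2 (1.05 equiv), −78 to 0 °C; aq. NH4Cl
Reagents that add atoms: N-phenylbis(trifluoromethanesulfonimide) O=S(=O)(N(c1ccccc1)S(=O)(=O)C(F)(F)F)C(F)(F)F
Why: Enol triflate formation by way of a dianion: the first equivalent of base turns the β-keto sulfone into its stabilized enolate and so masks C3, the second removes H-8 (the only α-hydrogen of the C9 ketone, C10 being quaternary), and the more basic ketone enolate of 10 should be O-sulfonylated first.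

**Step 4**
Reactants: 11 C9 enol triflate
Product: 12 4,4,10-trimethyl-3-oxo-trans-octal-8-en-9-yl trifluoromethanesulfonate
Conditions: SmI2, THF/MeOH, −78 °C
Reagents that add atoms: none
Why: Reductive desulfonylation: electron transfer from SmI2 to the β-keto sulfone cleaves the C2–S bond and methanol protonates the samarium enolate, while the enol triflate and the hindered ketone should not be reduced at −78 °C.

**Step 5**
Reactants: 13 (R)-3-methylglutaric acid monomethyl ester
Product: 14 methyl (R)-5-hydroxy-3-methylpentanoate
Conditions: BH3·SMe2, THF, 0 °C to rt; MeOH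
Reagents that add atoms: none
Why: Chemoselective borane reduction of the carboxylic acid (through the acyloxyborane) in the presence of the methyl ester; the stereocenter is not touched and the hydroxy ester is used at once to avoid lactonization.

**Step 6**
Reactants: 14 methyl (R)-5-hydroxy-3-methylpentanoate
Product: 15 methyl (S)-5-iodo-3-methylpentanoate
Conditions: I2, PPh3, imidazole, CH2Cl2, 0 °C
Reagents that add atoms: iodine II
Why: Appel-type iodination (SN2 at the primary carbinol carbon via the alkoxyphosphonium ion) leaves the remote stereocenter untouched, the descriptor changing only by priority.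

**Step 7**
Reactants: 12 enol triflate; 15 methyl (S)-5-iodo-3-methylpentanoate
Product: 17 methyl (3R)-3-methyl-5-(4,4,10-trimethyl-3-oxo-trans-octal-8-en-9-yl)pentanoate, via alkylzinc iodide 16 (not isolated)
Conditions: 15, Zn, LiCl, THF, 40 °C; then 12, PdCl2(dppf) (5 mol %), THF/NMP, 50 °C
Reagents that add atoms: none
Why: Negishi coupling: LiCl-assisted insertion of zinc into the primary C–I bond tolerates the ester, and oxidative addition of zerovalent palladium to the enol triflate, transmetalation and reductive elimination should form C9–C11, the bidentate dppf ligand suppressing β-hydride elimination and the C3 ketone being inert to the organozinc.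

**Step 8**
Reactants: 17 keto ester
Product: 18 methyl 3-hydroxylabd-8-en-15-oate with the axial (3S) hydroxyl
Conditions: LiBH(s-Bu)3 (L-Selectride), THF, −78 to 0 °C; aq. NH4Cl
Reagents that add atoms: none
Why: Ketone reduction with a bulky trialkylborohydride, which attacks C3 along the equatorial trajectory because the axial path is blocked by the axial hydrogens at C1 and C5, should give the axial alcohol cis to H-5 as required, and the ester is not reduced at low temperature.

**Step 9**
Reactants: 18 axial alcohol
Product: 19 methyl 3-acetoxylabd-8-en-15-oate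
Conditions: Ac2O, pyridine, DMAP, rt to 40 °C
Reagents that add atoms: acetic anhydride CC(=O)OC(C)=O
Why: DMAP-catalysed acylation of the hindered axial secondary alcohol proceeds at oxygen and so retains the C3 configuration.

**Step 10**
Reactants: 19 acetate
Product: 21 methyl 3-acetoxy-8-hydroxy-17-norlabdan-15-oate, via alkylborane 20 (not isolated)
Conditions: BH3·SMe2, THF, 0 °C to rt; then NaBO3·4H2O, H2O, rt
Reagents that add atoms: sodium perborate [Na+].[Na+].O[B-]1(O)OO[B-](O)(O)OO1
Why: Hydroboration–oxidation: boron adds to the less substituted C8 and hydrogen to C9 in a syn fashion from the face opposite the axial C10 methyl, which sets H-9 as in the target (side chain equatorial), and perborate oxidizes the C–B bond with retention under near-neutral conditions that spare both esters.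

**Step 11**
Reactants: 21 C8 alcohol
Product: 22 methyl 3-acetoxy-8-oxo-17-norlabdan-15-oate
Conditions: Dess–Martin periodinane, NaHCO3, CH2Cl2, rt
Reagents that add atoms: none
Why: Dess–Martin oxidation of the secondary alcohol under buffered conditions; C9 keeps its configuration, which is also the thermodynamically favoured one (equatorial side chain) next to the new ketone.

**Step 12**
Reactants: 22 8-ketone
Product: 23 methyl ester of the target
Conditions: Ph3PCH3Br, KOtBu, THF/toluene, 0 to 60 °C
Reagents that add atoms: methyltriphenylphosphonium bromide C[P+](c1ccccc1)(c1ccccc1)c1ccccc1.[Br-]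
Why: Wittig methylenation of the 8-ketone, a reaction established for 8-oxolabdanes; the non-stabilized ylide reacts with the ketone much faster than with the two esters, and any enolization at C9 returns the stable equatorial epimer.

**Step 13**
Reactants: 23 methyl ester of the target
Product: 24 target acid
Conditions: LiI, pyridine, reflux; then cold 1 M HCl
Reagents that add atoms: none
Why: Nucleophilic demethylation (SN2 attack of iodide on the ester methyl group) should free the acid, while the acetate, whose O-alkyl carbon is secondary and neopentyl, is not cleaved and the exocyclic alkene meets no strong acid.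

**Compound list**
1 | (S)-(+)-carvone, (5S)-2-methyl-5-(prop-1-en-2-yl)cyclohex-2-en-1-one | CC1=CC[C@@H](CC1=O)C(C)=C | starting material
2 | methyl isobutyrate (methyl 2-methylpropanoate) | COC(=O)C(C)C | starting material
3 | phenyl vinyl sulfone | C=CS(=O)(=O)c1ccccc1 | starting material
4 | lithium enolate of 2 (lithium 1-methoxy-2-methylprop-1-en-1-olate), formed in situ | COC(O[Li])=C(C)C | intermediate
5 | lithium C9–C10 enolate of methyl 2-methyl-2-[2-methyl-3-oxo-5-(prop-1-en-2-yl)cyclohexyl]propanoate, ester-bearing group at C5 trans to the isopropenyl group, formed in situ | [Li]OC1=C(C)[C@@H](C(C)(C)C(=O)OC)C[C@H](C(C)=C)C1 | intermediate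
6 | α-lithio sulfone: methyl 2-[2-(2-lithio-2-phenylsulfonylethyl)-2-methyl-3-oxo-5-(prop-1-en-2-yl)cyclohexyl]-2-methylpropanoate, sulfonylethyl arm at C10 trans to the ester-bearing arm at C5, formed in situ | O=C1C[C@@H](C(C)=C)C[C@H](C(C)(C)C(=O)OC)[C@@]1(C)CC([Li])S(=O)(=O)c2ccccc2 | intermediate
7 | 7-isopropenyl-4,4,10-trimethyl-2-(phenylsulfonyl)-trans-decalin-3,9-dione (labdane numbering; C10 methyl trans to H-5, isopropenyl cis to H-5, ring fusion configured as in the target; both C2 epimers) | O=C1C[C@@H](C(C)=C)C[C@@H]2C(C)(C)C(=O)C(S(=O)(=O)c3ccccc3)C[C@@]12C | intermediate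
8 | α-methoxy hydroperoxide of 7 (C7 carries a 1-hydroperoxy-1-methoxyethyl group), formed in situ | O=C1C[C@@H](C(C)(OC)OO)C[C@@H]2C(C)(C)C(=O)C(S(=O)(=O)c3ccccc3)C[C@@]12C | intermediate
9 | 4,4,10-trimethyl-2-(phenylsulfonyl)-trans-decalin-3,9-dione (ring fusion as in the target; both C2 epimers) | O=C1CCC[C@@H]2C(C)(C)C(=O)C(S(=O)(=O)c3ccccc3)C[C@@]12C | intermediate
10 | dipotassium dianion of 9 (C2–C3 keto sulfone enolate and C8–C9 ketone enolate), formed in situ | [K]OC1=CCC[C@@H]2C(C)(C)C(O[K])=C(S(=O)(=O)c3ccccc3)C[C@@]12C | intermediate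
11 | 4,4,10-trimethyl-3-oxo-2-(phenylsulfonyl)-trans-octal-8-en-9-yl trifluoromethanesulfonate | FC(F)(F)S(=O)(=O)OC1=CCC[C@@H]2C(C)(C)C(=O)C(S(=O)(=O)c3ccccc3)C[C@@]12C | intermediate
12 | 4,4,10-trimethyl-3-oxo-trans-octal-8-en-9-yl trifluoromethanesulfonate | FC(F)(F)S(=O)(=O)OC1=CCC[C@@H]2C(C)(C)C(=O)CC[C@@]12C | intermediate
13 | (R)-3-methylglutaric acid monomethyl ester, (R)-5-methoxy-3-methyl-5-oxopentanoic acid | OC(=O)C[C@@H](C)CC(=O)OC | starting material
14 | methyl (R)-5-hydroxy-3-methylpentanoate | OCC[C@@H](C)CC(=O)OC | intermediate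
15 | methyl (S)-5-iodo-3-methylpentanoate | ICC[C@@H](C)CC(=O)OC | intermediate
16 | [(3S)-5-methoxy-3-methyl-5-oxopentyl]zinc iodide, formed in situ | I[Zn]CC[C@@H](C)CC(=O)OC | intermediate
17 | methyl (3R)-3-methyl-5-(4,4,10-trimethyl-3-oxo-trans-octal-8-en-9-yl)pentanoate (methyl 3-oxolabd-8-en-15-oate, ring fusion and C13 as in the target) | COC(=O)C[C@H](C)CCC1=CCC[C@@H]2C(C)(C)C(=O)CC[C@@]12C | intermediate
18 | methyl 3-hydroxylabd-8-en-15-oate, hydroxyl axial, (3S), cis to H-5 | COC(=O)C[C@H](C)CCC1=CCC[C@@H]2C(C)(C)[C@@H](O)CC[C@@]12C | intermediate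
19 | methyl 3-acetoxylabd-8-en-15-oate, acetoxy axial, (3S) | COC(=O)C[C@H](C)CCC1=CCC[C@@H]2C(C)(C)[C@@H](OC(C)=O)CC[C@@]12C | intermediate
20 | C8 alkylborane of 19 (boron on C8 and H-9 on the face opposite the C10 methyl), formed in situ | [BH2][C@H]1CC[C@@H]2C(C)(C)[C@@H](OC(C)=O)CC[C@@]2(C)[C@@H]1CC[C@@H](C)CC(=O)OC | intermediate
21 | methyl 3-acetoxy-8-hydroxy-17-norlabdan-15-oate (8-OH and H-9 cis, both trans to the C10 methyl) | O[C@H]1CC[C@@H]2C(C)(C)[C@@H](OC(C)=O)CC[C@@]2(C)[C@@H]1CC[C@@H](C)CC(=O)OC | intermediate
22 | methyl 3-acetoxy-8-oxo-17-norlabdan-15-oate (side chain at C9 equatorial, as in the target) | O=C1CC[C@@H]2C(C)(C)[C@@H](OC(C)=O)CC[C@@]2(C)[C@@H]1CC[C@@H](C)CC(=O)OC | intermediate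
23 | methyl (3S,5S,9R,10S,13R)-3-acetoxylabd-8(17)-en-15-oate | C=C1CC[C@@H]2C(C)(C)[C@@H](OC(C)=O)CC[C@@]2(C)[C@@H]1CC[C@@H](C)CC(=O)OC | intermediate
24 | (3R)-5-[(1R,4aS,6S,8aS)-6-acetoxy-5,5,8a-trimethyl-2-methylidenedecahydronaphthalen-1-yl]-3-methylpentanoic acid | C=C1CC[C@@H]2C(C)(C)[C@@H](OC(C)=O)CC[C@@]2(C)[C@@H]1CC[C@@H](C)CC(=O)O | target

**Totals**
Total step count: 13 (steps 5 and 6 prepare the side-chain iodide).
Longest linear sequence: 11 steps (steps 1–4 and 7–13).

**Steps most likely to fail**

Step 1. What may go wrong: incomplete Michael addition of the tetrasubstituted enolate 5 to the acceptor, anionic polymerization of the vinyl sulfone, equilibration of 5 to the C8 enolate, or slow Claisen closure on the hindered ester. Fallback, from 1 back to 7: treat 1 with 1-methoxy-2-methyl-1-(trimethylsilyloxy)prop-1-ene and catalytic Me3SiOTf in CH2Cl2 at −78 °C (Mukaiyama–Michael addition, again anti to the isopropenyl group) and isolate the trimethylsilyl enol ether F1. Regenerate the lithium enolate 5 from it with MeLi in THF at 0 °C, add 3 at −78 °C and quench cold with acetic acid to isolate the keto ester sulfone F2. Close ring A separately with LiN(SiMe3)2 in THF at 0 °C to rt, which returns to the route at 7.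

Step 3. What may go wrong: sulfonylation at the keto sulfone oxygen, bis-triflation, or incomplete formation of the second enolate. Fallback, from 9 back to 17: condense the less hindered C9 ketone of 9 with hydrazine hydrate (EtOH, Et3N, 50 °C) to give the C9 hydrazone F3. Convert it with I2 and tetramethylguanidine in THF (Barton vinyl iodide synthesis) into the C9 vinyl iodide F4. Remove the sulfone with SmI2 in THF/MeOH at −78 °C to give the vinyl iodide ketone F5, and couple F5 with zinc reagent 16 under the conditions of step 7, which returns to the route at 17.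

Step 10. What may go wrong: slow hydroboration of the hindered trisubstituted alkene next to the quaternary C10, with competing reduction of the acetate or the methyl ester by borane. Fallback, from 19 back to 22: dihydroxylate the Δ8(9) alkene with OsO4 and N-methylmorpholine N-oxide in acetone/H2O from the face opposite the C10 methyl to give the 8,9-diol F6. Oxidize its secondary C8 hydroxyl with Dess–Martin periodinane to the α-hydroxy ketone F7. Remove the tertiary C9 hydroxyl with SmI2 in THF/MeOH, then equilibrate C9 with DBU to the equatorial epimer, which is 22.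

**Further compounds**
F1 | step 1 | trimethylsilyl enol ether of methyl 2-methyl-2-[2-methyl-3-oxo-5-(prop-1-en-2-yl)cyclohexyl]propanoate (C9–C10 enol ether, C5 substituent trans to isopropenyl) | C[Si](C)(C)OC1=C(C)[C@@H](C(C)(C)C(=O)OC)C[C@H](C(C)=C)C1
F2 | step 1 | methyl 2-methyl-2-[2-methyl-3-oxo-2-(2-phenylsulfonylethyl)-5-(prop-1-en-2-yl)cyclohexyl]propanoate (sulfonylethyl arm trans to the ester-bearing arm) | O=C1C[C@@H](C(C)=C)C[C@H](C(C)(C)C(=O)OC)[C@@]1(C)CCS(=O)(=O)c2ccccc2
F3 | step 3 | C9 hydrazone of 9 | NN=C1CCC[C@@H]2C(C)(C)C(=O)C(S(=O)(=O)c3ccccc3)C[C@@]12C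
F4 | step 3 | 9-iodo-4,4,10-trimethyl-2-(phenylsulfonyl)-trans-octal-8-en-3-one | IC1=CCC[C@@H]2C(C)(C)C(=O)C(S(=O)(=O)c3ccccc3)C[C@@]12C
F5 | step 3 | 9-iodo-4,4,10-trimethyl-trans-octal-8-en-3-one | IC1=CCC[C@@H]2C(C)(C)C(=O)CC[C@@]12C
F6 | step 10 | methyl 3-acetoxy-8,9-dihydroxy-17-norlabdan-15-oate (both hydroxyls cis, trans to the C10 methyl) | O[C@H]1CC[C@@H]2C(C)(C)[C@@H](OC(C)=O)CC[C@@]2(C)[C@]1(O)CC[C@@H](C)CC(=O)OC
F7 | step 10 | methyl 3-acetoxy-9-hydroxy-8-oxo-17-norlabdan-15-oate | O=C1CC[C@@H]2C(C)(C)[C@@H](OC(C)=O)CC[C@@]2(C)[C@]1(O)CC[C@@H](C)CC(=O)OC
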